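**Strategy.** Elemane numbering is used. The cyclohexane ring is cut at C5–C6 and C9–C10, the two ring bonds that flank the C5–C10 bond. C5 (methine with the 3-hydroxyprop-1-en-2-yl group) and C10 (quaternary; methyl, vinyl) are each the allyl terminus of a homoallylic alcohol (free C6 carbinol, acylated C9 carbinol). One pot therefore makes both bonds by tandem allylboration: an enantioenriched 1,2-bis(boronate) from a Z-triene adds to the free aldehyde of a 1,4-dialdehyde surrogate that already holds C7 and C8; acid then unmasks the second aldehyde and the newly formed allylboronate closes the ring, setting four stereocentres.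

Key step: step 8

Remark (numbering): C10 is the quaternary ring carbon (methyl, vinyl C1=C2); C5 bears C4(=C3H2)–C15H2OH; C6 bears the free OH; C7 and C8 are the lactone fusion carbons (C8–O); C9 bears the isobutyrate; C11 (=C13H2) and C12 (C=O) are the lactone carbons.

Remark (assumption): the (S,S)-configured TADDOL phosphonite is taken to deliver the (S)-allylic boronate 10 in step 6; if the facial sense is the opposite one, the (R,R)-ligand is used.

**Route**

Step 1
Reactants: 1 prop-2-yn-1-ol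
Product: 3 (2Z)-3-iodo-2-methylprop-2-en-1-ol, via alkenylmagnesium alkoxide 2 (not isolated)
Conditions: MeMgBr (2.5 equiv), CuI (10 mol%), THF, −10 → 23 °C; then I2, −78 → 0 °C
Reagents that add atoms: methylmagnesium bromide, C[Mg]Br; iodine, II
Why: Copper-catalysed anti-carbomagnesiation of the propargylic alkoxide places methyl on the internal carbon and magnesium cis to the CH2O group in a five-membered chelate, so iodinolysis with retention should give the (Z)-vinyl iodide.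

Step 2
Reactants: 4 2-bromoprop-2-en-1-ol
Product: 5 [(2-bromoprop-2-en-1-yl)oxy](tert-butyl)diphenylsilane
Conditions: tert-butyl(chloro)diphenylsilane, imidazole, CH2Cl2, 0 → 23 °C
Reagents that add atoms: tert-butyl(chloro)diphenylsilane, CC(C)(C)[Si](Cl)(c1ccccc1)c1ccccc1
Why: Standard silylation of a primary alcohol; the acid-stable TBDPS ether is chosen because it must survive the aqueous acid of step 8 and the TFA of step 9.

Step 3
Reactants: 5 [(2-bromoprop-2-en-1-yl)oxy](tert-butyl)diphenylsilane; 3 (2Z)-3-iodo-2-methylprop-2-en-1-ol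
Product: 7 (2Z)-5-{[tert-butyl(diphenyl)silyl]oxy}-2-methyl-4-methylidenepent-2-en-1-ol, via alkenyl pinacol boronate 6 (not isolated)
Conditions: B2pin2, PdCl2(dppf) (3 mol%), KOAc, 1,4-dioxane, 80 °C; then 3, aq. K3PO4, 60 °C
Reagents that add atoms: none
Why: Miyaura borylation of the alkenyl bromide followed in the same flask by Suzuki–Miyaura coupling proceeds with retention at both sp2 carbons, so the (Z)-trisubstituted alkene of 3 is carried into the 1,3-diene.

Step 4
Reactants: 7 (2Z)-5-{[tert-butyl(diphenyl)silyl]oxy}-2-methyl-4-methylidenepent-2-en-1-ol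
Product: 8 (2Z)-5-{[tert-butyl(diphenyl)silyl]oxy}-2-methyl-4-methylidenepent-2-enal
Conditions: Dess–Martin periodinane, NaHCO3, CH2Cl2, 0 °C
Reagents that add atoms: none
Why: Buffered Dess–Martin oxidation converts the allylic alcohol into the enal without acid or base strong enough to isomerise the (Z)-alkene.

Step 5
Reactants: 8 (2Z)-5-{[tert-butyl(diphenyl)silyl]oxy}-2-methyl-4-methylidenepent-2-enal
Product: 9 tert-butyl{[(3Z)-4-methyl-2-methylidenehexa-3,5-dien-1-yl]oxy}diphenylsilane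
Conditions: Ph3PCH3Br, KN(SiMe3)2, THF, −78 → 0 °C
Reagents that add atoms: methyltriphenylphosphonium bromide, C[P+](c1ccccc1)(c1ccccc1)c1ccccc1.[Br-]
Why: Wittig methylenation with the non-stabilised ylide at low temperature should install the vinyl group and leave the (Z)-alkene and the silyl ether untouched.

Step 6
Reactants: 9 tert-butyl{[(3Z)-4-methyl-2-methylidenehexa-3,5-dien-1-yl]oxy}diphenylsilane
Product: 10 tert-butyl{[(3Z,5S)-4-methyl-2-methylidene-5,6-bis(4,4,5,5-tetramethyl-1,3,2-dioxaborolan-2-yl)hex-3-en-1-yl]oxy}diphenylsilane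
Conditions: B2pin2, Pt(dba)3 (3 mol%), (S,S)-3,5-di-iso-propylphenyl-TADDOL phenylphosphonite (6 mol%), THF, 60 °C
Reagents that add atoms: bis(pinacolato)diboron, CC1(C)OB(OC1(C)C)B1OC(C)(C)C(C)(C)O1
Why: Platinum-catalysed enantioselective 1,2-diboration of a cis-1,3-diene: the substituent cis to the vinyl group blocks the s-cis conformer needed for 1,4-addition, the monosubstituted vinyl group should react before the 1,1-disubstituted terminus, and the chiral phosphonite sets the boron-bearing allylic stereocentre.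

Step 7
Reactants: 11 tert-butyl 4-oxobutanoate; 12 2,2-dimethoxyacetaldehyde
Product: 14 tert-butyl (3R,4S)-3-formyl-5,5-dimethoxy-4-[(triethylsilyl)oxy]pentanoate, via anti-aldol adduct 13 (not isolated)
Conditions: D-proline (20 mol%), DMF, 4 °C, slow addition of 11; extractive work-up; then Et3SiOTf, 2,6-lutidine, CH2Cl2, −78 °C
Reagents that add atoms: triethylsilyl trifluoromethanesulfonate, CC[Si](CC)(CC)OS(=O)(=O)C(F)(F)F
Why: Proline-catalysed direct cross-aldol reaction (enamine of 11, activated acceptor 12) should give the anti-aldol through the acid-directed chair transition state, with D-proline setting C7 and C8; low-temperature silylation then blocks retro-aldol and dehydration.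

Step 8
Reactants: 10 tert-butyl{[(3Z,5S)-4-methyl-2-methylidene-5,6-bis(4,4,5,5-tetramethyl-1,3,2-dioxaborolan-2-yl)hex-3-en-1-yl]oxy}diphenylsilane; 14 tert-butyl (3R,4S)-3-formyl-5,5-dimethoxy-4-[(triethylsilyl)oxy]pentanoate
Product: 17 tert-butyl 2-[(1S,2R,3S,4S,5R,6S)-3-(3-{[tert-butyl(diphenyl)silyl]oxy}prop-1-en-2-yl)-4-ethenyl-2,5,6-trihydroxy-4-methylcyclohexyl]acetate, via mono-allylation borate 15 (not isolated), via unmasked hydroxy aldehyde 16 (not isolated)
Conditions: toluene, 45 °C, 24 h; then THF, 1 M aq. HCl, 23 °C, 12 h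
Reagents that add atoms: water, O
Why: The secondary allylic boronate of 10 adds to the only free carbonyl of 14 through a chair Zimmerman–Traxler transition state (γ-attack, C5–C6 bond), which turns the primary boronate into a new (E)-allylic boronate (15); aqueous acid then removes the TES group and the dimethyl acetal, and the freed C9 aldehyde of 16 is attacked intramolecularly by the γ,γ-disubstituted allylboronate (C9–C10 bond). The closest known reaction type is the tandem allylation–allylation of 1,4-dicarbonyl compounds with diene-derived 1,2-bis(boronates), run here with the second carbonyl group released in the flask as in unmasking-triggered intramolecular allylborations. The cyclohexane closes by 6-exo attack on the carbonyl carbon through a trans-decalin-like double chair (boron-containing six-ring fused to the forming carbocycle) in which the C5 side chain, the C6 hydroxyl and the C7 acetate arm are equatorial and only the C8 hydroxyl is axial. C5 and C6 are set by the boron-bearing stereocentre of 10: the γ-substituent cis to it is axial, so A(1,3) strain forces the CH2Bpin group equatorial, which fixes the aldehyde face (C5/C6 syn) and the (E)-geometry of 15; C9 and C10 then follow from this (E)-geometry in the double chair (new hydroxyl and vinyl equatorial, methyl axial). The step needs site selectivity between C6 and C9 (secured by keeping C9 as the acetal until the first addition is over), γ- rather than ε-attack of the dienylboronate (six-membered transition state) and reagent control over the anti-Felkin bias that (Z)-type allylboronates show with α-branched aldehydes (secured by the α-stereocentre of 10).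

Step 9
Reactants: 17 tert-butyl 2-[(1S,2R,3S,4S,5R,6S)-3-(3-{[tert-butyl(diphenyl)silyl]oxy}prop-1-en-2-yl)-4-ethenyl-2,5,6-trihydroxy-4-methylcyclohexyl]acetate
Product: 18 (3aS,4R,5S,6S,7R,7aS)-5-(3-{[tert-butyl(diphenyl)silyl]oxy}prop-1-en-2-yl)-6-ethenyl-4,7-dihydroxy-6-methylhexahydro-1-benzofuran-2(3H)-one
Conditions: CF3CO2H/CH2Cl2 (1:5), 0 °C; aq. NaHCO3 work-up
Reagents that add atoms: none
Why: Acidolysis of the tert-butyl ester and lactonisation: of the two γ-hydroxyls only the axial C8 hydroxyl, cis to the acetic acid arm, should close readily to a cis-fused γ-lactone (the trans-fused alternative from the equatorial C6 hydroxyl is strained), as is known for 2-hydroxycyclohexylacetic acids.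

Step 10
Reactants: 18 (3aS,4R,5S,6S,7R,7aS)-5-(3-{[tert-butyl(diphenyl)silyl]oxy}prop-1-en-2-yl)-6-ethenyl-4,7-dihydroxy-6-methylhexahydro-1-benzofuran-2(3H)-one
Product: 19 (3aR,4R,5S,6S,7R,7aS)-5-(3-{[tert-butyl(diphenyl)silyl]oxy}prop-1-en-2-yl)-6-ethenyl-7-hydroxy-6-methyl-4-[(triethylsilyl)oxy]hexahydro-1-benzofuran-2(3H)-one
Conditions: Et3SiCl (1.1 equiv), imidazole, DMF, 0 °C
Reagents that add atoms: chlorotriethylsilane, CC[Si](Cl)(CC)CC
Why: Kinetic monosilylation: the C6 carbinol is flanked by two methine carbons and should react first, whereas the C9 carbinol is neopentyl (next to quaternary C10) and deactivated by the vicinal lactone oxygen.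

Step 11
Reactants: 19 (3aR,4R,5S,6S,7R,7aS)-5-(3-{[tert-butyl(diphenyl)silyl]oxy}prop-1-en-2-yl)-6-ethenyl-7-hydroxy-6-methyl-4-[(triethylsilyl)oxy]hexahydro-1-benzofuran-2(3H)-one
Product: 22 (3aR,4R,5S,6S,7R,7aS)-5-(3-{[tert-butyl(diphenyl)silyl]oxy}prop-1-en-2-yl)-6-ethenyl-7-hydroxy-6-methyl-3-methylidene-4-[(triethylsilyl)oxy]hexahydro-1-benzofuran-2(3H)-one, via Mannich base 20 (not isolated), via trimethylammonium iodide 21 (not isolated)
Conditions: LiN(iPr)2 (2.5 equiv), THF, −78 °C; CH2=NMe2+ I−, −78 → 0 °C; then MeI, MeOH, 23 °C; then aq. NaHCO3, EtOAc, 23 °C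
Reagents that add atoms: N,N-dimethylmethyleneiminium iodide, C=[N+](C)C.[I-]
Why: α-Methylenation of the γ-lactone by Mannich reaction of its lithium enolate with Eschenmoser's salt, N-methylation and Hofmann-type elimination; the extra base only converts the free C9 hydroxyl into its alkoxide, and no enolisable ester is present yet.

Step 12
Reactants: 22 (3aR,4R,5S,6S,7R,7aS)-5-(3-{[tert-butyl(diphenyl)silyl]oxy}prop-1-en-2-yl)-6-ethenyl-7-hydroxy-6-methyl-3-methylidene-4-[(triethylsilyl)oxy]hexahydro-1-benzofuran-2(3H)-one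
Product: 23 (3aR,4R,5S,6S,7R,7aS)-5-(3-{[tert-butyl(diphenyl)silyl]oxy}prop-1-en-2-yl)-6-ethenyl-6-methyl-3-methylidene-2-oxo-4-[(triethylsilyl)oxy]octahydro-1-benzofuran-7-yl 2-methylpropanoate
Conditions: 2-methylpropanoyl chloride (3 equiv), DMAP (0.3 equiv), pyridine, CH2Cl2, 0 → 23 °C
Reagents that add atoms: 2-methylpropanoyl chloride, CC(C)C(=O)Cl
Why: DMAP-catalysed acylation of the only free hydroxyl; the hindered C9 carbinol needs the acyl chloride and nucleophilic catalysis.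

Step 13
Reactants: 23 (3aR,4R,5S,6S,7R,7aS)-5-(3-{[tert-butyl(diphenyl)silyl]oxy}prop-1-en-2-yl)-6-ethenyl-6-methyl-3-methylidene-2-oxo-4-[(triethylsilyl)oxy]octahydro-1-benzofuran-7-yl 2-methylpropanoate
Product: 24 (3aS,4R,5S,6S,7R,7aS)-6-ethenyl-4-hydroxy-5-(3-hydroxyprop-1-en-2-yl)-6-methyl-3-methylidene-2-oxooctahydro-1-benzofuran-7-yl 2-methylpropanoate
Conditions: HF·pyridine, pyridine, THF, 0 → 23 °C
Reagents that add atoms: none
Why: Cleavage of both silyl ethers under buffered acidic fluoride conditions should spare the isobutyrate and the α-methylene lactone, since no basic fluoride is present to trigger acyl migration or oxa-Michael addition.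

**Compound list**

1 | prop-2-yn-1-ol | C#CCO | starting material
2 | bromomagnesium alkoxide of (2Z)-3-(bromomagnesio)-2-methylprop-2-en-1-ol | Br[Mg]/C=C(C)\CO[Mg]Br | intermediate
3 | (2Z)-3-iodo-2-methylprop-2-en-1-ol | OC/C(C)=C\I | intermediate
4 | 2-bromoprop-2-en-1-ol | C=C(Br)CO | starting material
5 | [(2-bromoprop-2-en-1-yl)oxy](tert-butyl)diphenylsilane | C=C(Br)CO[Si](c1ccccc1)(c1ccccc1)C(C)(C)C | intermediate
6 | tert-butyl(diphenyl){[2-(4,4,5,5-tetramethyl-1,3,2-dioxaborolan-2-yl)prop-2-en-1-yl]oxy}silane | C=C(B1OC(C)(C)C(C)(C)O1)CO[Si](c1ccccc1)(c1ccccc1)C(C)(C)C | intermediate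
7 | (2Z)-5-{[tert-butyl(diphenyl)silyl]oxy}-2-methyl-4-methylidenepent-2-en-1-ol | OC/C(C)=C\C(=C)CO[Si](c1ccccc1)(c1ccccc1)C(C)(C)C | intermediate
8 | (2Z)-5-{[tert-butyl(diphenyl)silyl]oxy}-2-methyl-4-methylidenepent-2-enal | O=C/C(C)=C\C(=C)CO[Si](c1ccccc1)(c1ccccc1)C(C)(C)C | intermediate
9 | tert-butyl{[(3Z)-4-methyl-2-methylidenehexa-3,5-dien-1-yl]oxy}diphenylsilane | C=C/C(C)=C\C(=C)CO[Si](c1ccccc1)(c1ccccc1)C(C)(C)C | intermediate
10 | tert-butyl{[(3Z,5S)-4-methyl-2-methylidene-5,6-bis(4,4,5,5-tetramethyl-1,3,2-dioxaborolan-2-yl)hex-3-en-1-yl]oxy}diphenylsilane | CC1(C)OB(C[C@H](B2OC(C)(C)C(C)(C)O2)/C(C)=C\C(=C)CO[Si](c2ccccc2)(c2ccccc2)C(C)(C)C)OC1(C)C | intermediate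
11 | tert-butyl 4-oxobutanoate | O=CCCC(=O)OC(C)(C)C | starting material
12 | 2,2-dimethoxyacetaldehyde | O=CC(OC)OC | starting material
13 | tert-butyl (3R,4S)-3-formyl-4-hydroxy-5,5-dimethoxypentanoate | O=C[C@H](CC(=O)OC(C)(C)C)[C@H](O)C(OC)OC | intermediate
14 | tert-butyl (3R,4S)-3-formyl-5,5-dimethoxy-4-[(triethylsilyl)oxy]pentanoate | O=C[C@H](CC(=O)OC(C)(C)C)[C@H](O[Si](CC)(CC)CC)C(OC)OC | intermediate
15 | tert-butyl (3S,4S)-3-{(1R,2R,3E)-2-(3-{[tert-butyl(diphenyl)silyl]oxy}prop-1-en-2-yl)-3-methyl-5-(pinacolboryl)-1-[(pinacolboryl)oxy]pent-3-en-1-yl}-5,5-dimethoxy-4-[(triethylsilyl)oxy]pentanoate | CC1(C)OB(C/C=C(C)/[C@H](C(=C)CO[Si](c2ccccc2)(c2ccccc2)C(C)(C)C)[C@@H](OB2OC(C)(C)C(C)(C)O2)[C@H](CC(=O)OC(C)(C)C)[C@H](O[Si](CC)(CC)CC)C(OC)OC)OC1(C)C | intermediate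
16 | tert-butyl (3S,4S)-3-{(1R,2R,3E)-2-(3-{[tert-butyl(diphenyl)silyl]oxy}prop-1-en-2-yl)-1-hydroxy-3-methyl-5-(pinacolboryl)pent-3-en-1-yl}-4-hydroxy-5-oxopentanoate | CC1(C)OB(C/C=C(C)/[C@H](C(=C)CO[Si](c2ccccc2)(c2ccccc2)C(C)(C)C)[C@@H](O)[C@H](CC(=O)OC(C)(C)C)[C@H](O)C=O)OC1(C)C | intermediate
17 | tert-butyl 2-[(1S,2R,3S,4S,5R,6S)-3-(3-{[tert-butyl(diphenyl)silyl]oxy}prop-1-en-2-yl)-4-ethenyl-2,5,6-trihydroxy-4-methylcyclohexyl]acetate | C=C[C@@]1(C)[C@H](C(=C)CO[Si](c2ccccc2)(c2ccccc2)C(C)(C)C)[C@@H](O)[C@H](CC(=O)OC(C)(C)C)[C@H](O)[C@@H]1O | intermediate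
18 | (3aS,4R,5S,6S,7R,7aS)-5-(3-{[tert-butyl(diphenyl)silyl]oxy}prop-1-en-2-yl)-6-ethenyl-4,7-dihydroxy-6-methylhexahydro-1-benzofuran-2(3H)-one | C=C[C@@]1(C)[C@H](C(=C)CO[Si](c2ccccc2)(c2ccccc2)C(C)(C)C)[C@@H](O)[C@@H]2CC(=O)O[C@@H]2[C@@H]1O | intermediate
19 | (3aR,4R,5S,6S,7R,7aS)-5-(3-{[tert-butyl(diphenyl)silyl]oxy}prop-1-en-2-yl)-6-ethenyl-7-hydroxy-6-methyl-4-[(triethylsilyl)oxy]hexahydro-1-benzofuran-2(3H)-one | C=C[C@@]1(C)[C@H](C(=C)CO[Si](c2ccccc2)(c2ccccc2)C(C)(C)C)[C@@H](O[Si](CC)(CC)CC)[C@@H]2CC(=O)O[C@@H]2[C@@H]1O | intermediate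
20 | 3-[(dimethylamino)methyl] derivative of 19 (Mannich base, mixture at the lactone α-carbon) | C=C[C@@]1(C)[C@H](C(=C)CO[Si](c2ccccc2)(c2ccccc2)C(C)(C)C)[C@@H](O[Si](CC)(CC)CC)[C@@H]2C(CN(C)C)C(=O)O[C@@H]2[C@@H]1O | intermediate
21 | trimethylammonium iodide of 20 | C=C[C@@]1(C)[C@H](C(=C)CO[Si](c2ccccc2)(c2ccccc2)C(C)(C)C)[C@@H](O[Si](CC)(CC)CC)[C@@H]2C(C[N+](C)(C)C)C(=O)O[C@@H]2[C@@H]1O.[I-] | intermediate
22 | (3aR,4R,5S,6S,7R,7aS)-5-(3-{[tert-butyl(diphenyl)silyl]oxy}prop-1-en-2-yl)-6-ethenyl-7-hydroxy-6-methyl-3-methylidene-4-[(triethylsilyl)oxy]hexahydro-1-benzofuran-2(3H)-one | C=C[C@@]1(C)[C@H](C(=C)CO[Si](c2ccccc2)(c2ccccc2)C(C)(C)C)[C@@H](O[Si](CC)(CC)CC)[C@@H]2C(=C)C(=O)O[C@@H]2[C@@H]1O | intermediate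
23 | (3aR,4R,5S,6S,7R,7aS)-5-(3-{[tert-butyl(diphenyl)silyl]oxy}prop-1-en-2-yl)-6-ethenyl-6-methyl-3-methylidene-2-oxo-4-[(triethylsilyl)oxy]octahydro-1-benzofuran-7-yl 2-methylpropanoate | C=C[C@@]1(C)[C@H](C(=C)CO[Si](c2ccccc2)(c2ccccc2)C(C)(C)C)[C@@H](O[Si](CC)(CC)CC)[C@@H]2C(=C)C(=O)O[C@@H]2[C@@H]1OC(=O)C(C)C | intermediate
24 | (3aS,4R,5S,6S,7R,7aS)-6-ethenyl-4-hydroxy-5-(3-hydroxyprop-1-en-2-yl)-6-methyl-3-methylidene-2-oxooctahydro-1-benzofuran-7-yl 2-methylpropanoate | C=C[C@@]1(C)[C@H](C(=C)CO)[C@@H](O)[C@@H]2C(=C)C(=O)O[C@@H]2[C@@H]1OC(=O)C(C)C | target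

**Step count.** Total: 13 steps. Longest linear sequence: 11 steps (steps 2, 3, 4, 5, 6, 8, 9, 10, 11, 12, 13 from 4; equally 1, 3, 4, 5, 6, 8–13 from 1).

**The three steps most likely to fail**

Step 8 (key step). The first addition may be slow because the reagent has to override the anti-Felkin preference of the α-branched aldehyde. In the acidic second stage the allylboronate may be protonated off before the acetal is hydrolysed. The ring closure may also leak through a less ordered transition state and erode the configuration at the quaternary carbon. The fallback sets out from 10 and 14 and comes back at 17, with the two allylations separated. 10 and 14 are combined as before, but the mixture is worked up with aqueous NaHCO3 to isolate tert-butyl (3S,4S)-3-{(1R,2R,3E)-2-(3-{[tert-butyl(diphenyl)silyl]oxy}prop-1-en-2-yl)-1-hydroxy-3-methyl-5-(pinacolboryl)pent-3-en-1-yl}-5,5-dimethoxy-4-[(triethylsilyl)oxy]pentanoate F1. Et3SiOTf (3 equiv) and 2,4,6-collidine in CH2Cl2 at 0 °C, then water, first silylate the new hydroxyl and then cleave the dimethyl acetal through its collidinium salt without protic acid, giving the aldehyde tert-butyl (3S,4S)-3-{(1R,2R,3E)-2-(3-{[tert-butyl(diphenyl)silyl]oxy}prop-1-en-2-yl)-3-methyl-5-(pinacolboryl)-1-[(triethylsilyl)oxy]pent-3-en-1-yl}-5-oxo-4-[(triethylsilyl)oxy]pentanoate F2. F2 should close thermally (toluene, 40 °C) by the same intramolecular allylboration to tert-butyl 2-[(1S,2R,3S,4S,5R,6S)-3-(3-{[tert-butyl(diphenyl)silyl]oxy}prop-1-en-2-yl)-4-ethenyl-5-hydroxy-4-methyl-2,6-bis[(triethylsilyl)oxy]cyclohexyl]acetate F3, and 1 M aq. HCl in THF removes both TES groups to return to 17.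

Step 6. The platinum catalyst may add across the 1,1-disubstituted terminus or across a longer conjugated path, the facial selectivity may be low on a 3-methyl-substituted diene, and the (Z)-triene may slowly electrocyclise on heating. The fallback sets out from 8 and comes back at 10. Ohira–Bestmann homologation (dimethyl (1-diazo-2-oxopropyl)phosphonate, K2CO3, MeOH) converts the aldehyde into the enyne tert-butyl{[(3Z)-4-methyl-2-methylidenehex-3-en-5-yn-1-yl]oxy}diphenylsilane F4. Chiral N-heterocyclic-carbene copper catalysis with B2pin2 and MeOH then performs a double protoboration of the terminal alkyne: site-selective Cu–B addition gives the alkenyl boronate tert-butyl{[(3Z,5E)-4-methyl-2-methylidene-6-(pinacolboryl)hexa-3,5-dien-1-yl]oxy}diphenylsilane F5, and enantioselective Cu–B addition to this vinyl boronate followed by protonation gives the vicinal bis(boronate) 10.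

Step 10. Discrimination between the two secondary hydroxyls may be poor, giving bis-silylation or silylation at C9. The fallback sets out from 17 and comes back at 23, differentiating the hydroxyls earlier through the cis-8,9-diol. Borinic acid catalysis (2-aminoethyl diphenylborinate 10 mol%, 2-methylpropanoyl chloride, iPr2NEt, MeCN) should acylate the equatorial hydroxyl of the cis-diol to tert-butyl 2-[(1S,2R,3S,4S,5R,6S)-3-(3-{[tert-butyl(diphenyl)silyl]oxy}prop-1-en-2-yl)-4-ethenyl-2,6-dihydroxy-4-methyl-5-[(2-methylpropanoyl)oxy]cyclohexyl]acetate F6. CF3CO2H in CH2Cl2 then closes the cis-lactone to (3aS,4R,5S,6S,7R,7aS)-5-(3-{[tert-butyl(diphenyl)silyl]oxy}prop-1-en-2-yl)-6-ethenyl-4-hydroxy-6-methyl-2-oxooctahydro-1-benzofuran-7-yl 2-methylpropanoate F7, and Et3SiOTf with 2,6-lutidine silylates the only free hydroxyl to the C6 triethylsilyl ether F8. LiN(iPr)2 at −78 °C and Eschenmoser's salt give the Mannich base F9, MeI gives the trimethylammonium iodide F10, and aqueous NaHCO3 eliminates to 23.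

Further compounds
F1 | step 8 | tert-butyl (3S,4S)-3-{(1R,2R,3E)-2-(3-{[tert-butyl(diphenyl)silyl]oxy}prop-1-en-2-yl)-1-hydroxy-3-methyl-5-(pinacolboryl)pent-3-en-1-yl}-5,5-dimethoxy-4-[(triethylsilyl)oxy]pentanoate | CC1(C)OB(C/C=C(C)/[C@H](C(=C)CO[Si](c2ccccc2)(c2ccccc2)C(C)(C)C)[C@@H](O)[C@H](CC(=O)OC(C)(C)C)[C@H](O[Si](CC)(CC)CC)C(OC)OC)OC1(C)C
F2 | step 8 | tert-butyl (3S,4S)-3-{(1R,2R,3E)-2-(3-{[tert-butyl(diphenyl)silyl]oxy}prop-1-en-2-yl)-3-methyl-5-(pinacolboryl)-1-[(triethylsilyl)oxy]pent-3-en-1-yl}-5-oxo-4-[(triethylsilyl)oxy]pentanoate | CC1(C)OB(C/C=C(C)/[C@H](C(=C)CO[Si](c2ccccc2)(c2ccccc2)C(C)(C)C)[C@@H](O[Si](CC)(CC)CC)[C@H](CC(=O)OC(C)(C)C)[C@H](O[Si](CC)(CC)CC)C=O)OC1(C)C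
F3 | step 8 | tert-butyl 2-[(1S,2R,3S,4S,5R,6S)-3-(3-{[tert-butyl(diphenyl)silyl]oxy}prop-1-en-2-yl)-4-ethenyl-5-hydroxy-4-methyl-2,6-bis[(triethylsilyl)oxy]cyclohexyl]acetate | C=C[C@@]1(C)[C@H](C(=C)CO[Si](c2ccccc2)(c2ccccc2)C(C)(C)C)[C@@H](O[Si](CC)(CC)CC)[C@H](CC(=O)OC(C)(C)C)[C@H](O[Si](CC)(CC)CC)[C@@H]1O
F4 | step 6 | tert-butyl{[(3Z)-4-methyl-2-methylidenehex-3-en-5-yn-1-yl]oxy}diphenylsilane | C#C/C(C)=C\C(=C)CO[Si](c1ccccc1)(c1ccccc1)C(C)(C)C
F5 | step 6 | tert-butyl{[(3Z,5E)-4-methyl-2-methylidene-6-(4,4,5,5-tetramethyl-1,3,2-dioxaborolan-2-yl)hexa-3,5-dien-1-yl]oxy}diphenylsilane | CC1(C)OB(/C=C/C(C)=C\C(=C)CO[Si](c2ccccc2)(c2ccccc2)C(C)(C)C)OC1(C)C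
F6 | step 10 | tert-butyl 2-[(1S,2R,3S,4S,5R,6S)-3-(3-{[tert-butyl(diphenyl)silyl]oxy}prop-1-en-2-yl)-4-ethenyl-2,6-dihydroxy-4-methyl-5-[(2-methylpropanoyl)oxy]cyclohexyl]acetate | C=C[C@@]1(C)[C@H](C(=C)CO[Si](c2ccccc2)(c2ccccc2)C(C)(C)C)[C@@H](O)[C@H](CC(=O)OC(C)(C)C)[C@H](O)[C@@H]1OC(=O)C(C)C
F7 | step 10 | (3aS,4R,5S,6S,7R,7aS)-5-(3-{[tert-butyl(diphenyl)silyl]oxy}prop-1-en-2-yl)-6-ethenyl-4-hydroxy-6-methyl-2-oxooctahydro-1-benzofuran-7-yl 2-methylpropanoate | C=C[C@@]1(C)[C@H](C(=C)CO[Si](c2ccccc2)(c2ccccc2)C(C)(C)C)[C@@H](O)[C@@H]2CC(=O)O[C@@H]2[C@@H]1OC(=O)C(C)C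
F8 | step 10 | (3aR,4R,5S,6S,7R,7aS)-5-(3-{[tert-butyl(diphenyl)silyl]oxy}prop-1-en-2-yl)-6-ethenyl-6-methyl-2-oxo-4-[(triethylsilyl)oxy]octahydro-1-benzofuran-7-yl 2-methylpropanoate | C=C[C@@]1(C)[C@H](C(=C)CO[Si](c2ccccc2)(c2ccccc2)C(C)(C)C)[C@@H](O[Si](CC)(CC)CC)[C@@H]2CC(=O)O[C@@H]2[C@@H]1OC(=O)C(C)C
F9 | step 10 | 3-[(dimethylamino)methyl] derivative of F8 (Mannich base) | C=C[C@@]1(C)[C@H](C(=C)CO[Si](c2ccccc2)(c2ccccc2)C(C)(C)C)[C@@H](O[Si](CC)(CC)CC)[C@@H]2C(CN(C)C)C(=O)O[C@@H]2[C@@H]1OC(=O)C(C)C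
F10 | step 10 | trimethylammonium iodide of F9 | C=C[C@@]1(C)[C@H](C(=C)CO[Si](c2ccccc2)(c2ccccc2)C(C)(C)C)[C@@H](O[Si](CC)(CC)CC)[C@@H]2C(C[N+](C)(C)C)C(=O)O[C@@H]2[C@@H]1OC(=O)C(C)C.[I-]
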